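**Retrosynthetic overview**
- The target is an anti 2-aryl-3-(arylmethyl)succinic acid 4-methyl ester. No ring is formed in the route: both benzene rings and the oxazolidinone auxiliary are bought intact.
- Key disconnection: the C2–C3 bond between the two succinate α-carbons. It is made by oxidative heterocoupling of two enolates, where Fe(acac)3 turns one enolate into an electrophilic α-carbonyl radical (a one-electron enolonium equivalent) that the other enolate captures.
- The partners are the 4-silyloxyphenylacetyl imide of (R)-4-benzyloxazolidin-2-one, which sets the aryl-bearing carbon and later becomes the free acid, and the methyl ester of the prenylated hydrocinnamate, which is already the final ester.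
- The aryl–prenyl bond comes from ortho C-prenylation of a sodium phenoxide; the imide comes from acylation of the auxiliary.
- Both phenols travel as TBS ethers and are freed last with fluoride (no acid, no hydrogenation, so the prenyl group is safe).

Assumption: the four starting materials in the compound list are taken as catalogue items, and all yields and diastereomer ratios quoted are estimates.

**Step 1**
Reactants: 1 4-hydroxyphenylacetic acid
Product: 3 2-[4-(tert-butyldimethylsilyloxy)phenyl]acetic acid, via bis-silyl ester 2 (not isolated)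
Conditions: TBSCl (2.4 equiv), imidazole (5 equiv), DMF, rt; then AcOH/THF/H2O (3:1:1), rt
Reagents that add atoms: tert-butyldimethylsilyl chloride, CC(C)(C)[Si](C)(C)Cl
Why: Imidazole-promoted silylation caps phenol and acid, and the silyl ester is far more labile than the aryl silyl ether, so aqueous acetic acid hydrolyses it selectively; no stereocentre is involved.

**Step 2**
Reactants: 3 2-[4-(tert-butyldimethylsilyloxy)phenyl]acetic acid; 4 (R)-4-benzyloxazolidin-2-one
Product: 6 (R)-4-benzyl-3-{2-[4-(tert-butyldimethylsilyloxy)phenyl]acetyl}oxazolidin-2-one, via mixed pivalic anhydride 5 (not isolated)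
Conditions: PivCl (1.1 equiv), Et3N (2.5 equiv), THF, −20 °C; then LiCl (1.1 equiv), 4 (1.0 equiv), −20 °C → rt
Reagents that add atoms: none
Why: Mixed-anhydride N-acylation of the Evans auxiliary, in which the oxazolidinone attacks the unhindered arylacetyl carbonyl rather than the pivaloyl one; the only stereocentre is bought with 4.

**Step 3**
Reactants: 7 methyl 3-(3-hydroxyphenyl)propanoate; 8 1-bromo-3-methylbut-2-ene (prenyl bromide)
Product: 10 methyl 3-[3-hydroxy-4-(3-methylbut-2-en-1-yl)phenyl]propanoate, via sodium phenoxide 9 (not isolated)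
Conditions: NaH (1.05 equiv), toluene, 0 °C → rt; then 8 (1.1 equiv), rt, 16 h; chromatography
Reagents that add atoms: none
Why: ortho C-alkylation of a sodium phenoxide contact ion pair in a non-polar solvent (phenoxide C-prenylation), favouring the ortho site para to the side chain over the hindered site between the two substituents (about 40–50% expected, O-prenyl ether and 2-prenyl isomer removed); no stereocentre is involved.

**Step 4**
Reactants: 10 methyl 3-[3-hydroxy-4-(3-methylbut-2-en-1-yl)phenyl]propanoate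
Product: 11 methyl 3-[3-(tert-butyldimethylsilyloxy)-4-(3-methylbut-2-en-1-yl)phenyl]propanoate
Conditions: TBSCl (1.2 equiv), imidazole (2.5 equiv), DMF, rt
Reagents that add atoms: tert-butyldimethylsilyl chloride, CC(C)(C)[Si](C)(C)Cl
Why: Standard phenol silylation, which removes the oxidisable and acidic phenol before the enolate chemistry; no stereocentre is involved.

**Step 5**
Reactants: 6 (R)-4-benzyl-3-{2-[4-(tert-butyldimethylsilyloxy)phenyl]acetyl}oxazolidin-2-one; 11 methyl 3-[3-(tert-butyldimethylsilyloxy)-4-(3-methylbut-2-en-1-yl)phenyl]propanoate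
Product: 14 methyl (2R,3R)-4-[(4R)-4-benzyl-2-oxooxazolidin-3-yl]-2-{[3-(tert-butyldimethylsilyloxy)-4-(3-methylbut-2-en-1-yl)phenyl]methyl}-3-[4-(tert-butyldimethylsilyloxy)phenyl]-4-oxobutanoate, via lithium imide enolate 12 (not isolated), via lithium ester enolate 13 (not isolated)
Conditions: 6 (1.0 equiv), 11 (1.3 equiv), LiN(iPr)2 (2.4 equiv), THF, −78 °C, 45 min; then Fe(acac)3 (2.2 equiv), −78 °C → rt; silica gel chromatography
Reagents that add atoms: none
Why: Oxidative enolate heterocoupling, in which trivalent iron oxidises one enolate to an α-carbonyl radical that bonds to the other enolate; the chelated Z-imide enolate reacts on the face away from the auxiliary benzyl group (as in alkylations of this auxiliary), fixing the aryl-bearing carbon as R, while the ester-bearing carbon is set only by the staggered all-anti approach (aryl anti to arylmethyl, acyl anti to ester), so a modest dr of about 2:1 is expected and the (2R,3R) isomer is separated from its C2 epimer as the imide.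

**Step 6**
Reactants: 14 methyl (2R,3R)-4-[(4R)-4-benzyl-2-oxooxazolidin-3-yl]-2-{[3-(tert-butyldimethylsilyloxy)-4-(3-methylbut-2-en-1-yl)phenyl]methyl}-3-[4-(tert-butyldimethylsilyloxy)phenyl]-4-oxobutanoate
Product: 16 (2R,3R)-2-[4-(tert-butyldimethylsilyloxy)phenyl]-3-{[3-(tert-butyldimethylsilyloxy)-4-(3-methylbut-2-en-1-yl)phenyl]methyl}-4-methoxy-4-oxobutanoic acid, via peroxy acid 15 (not isolated)
Conditions: LiOH·H2O (2 equiv), 30% H2O2 (5 equiv), THF/H2O 3:1, 0 °C, 1–2 h; then aq Na2SO3, 0 °C; then 1 M HCl to pH 3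
Reagents that add atoms: hydrogen peroxide, OO
Why: Hydroperoxide cleavage of the Evans imide, where the α-nucleophile attacks the exocyclic imide carbonyl much faster than the hindered methyl ester and is too weakly basic to epimerise the α-aryl centre, and sulfite reduces the peroxy acid before acidification so no free peracid meets the prenyl alkene; no new stereocentre.

**Step 7**
Reactants: 16 (2R,3R)-2-[4-(tert-butyldimethylsilyloxy)phenyl]-3-{[3-(tert-butyldimethylsilyloxy)-4-(3-methylbut-2-en-1-yl)phenyl]methyl}-4-methoxy-4-oxobutanoic acid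
Product: 17 (2R,3R)-2-(4-hydroxyphenyl)-3-{[3-hydroxy-4-(3-methylbut-2-en-1-yl)phenyl]methyl}-4-methoxy-4-oxobutanoic acid (CNP0437978.2)
Conditions: Bu4NF (4 equiv), AcOH (4 equiv), THF, 0 °C → rt; pH 3 aqueous work-up
Reagents that add atoms: none
Why: Fluoride-driven cleavage of both aryl silyl ethers, with acetic acid buffering so that the methyl ester and the α-aryl centre (now next to a carboxylate) are untouched and no strong acid is present to cyclise the ortho-prenylphenol to a chroman; no stereocentre changes.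

**Compound list**
1 | 4-hydroxyphenylacetic acid | OC(=O)Cc1ccc(O)cc1 | starting material
2 | tert-butyldimethylsilyl 2-[4-(tert-butyldimethylsilyloxy)phenyl]acetate | CC(C)(C)[Si](C)(C)OC(=O)Cc1ccc(O[Si](C)(C)C(C)(C)C)cc1 | intermediate
3 | 2-[4-(tert-butyldimethylsilyloxy)phenyl]acetic acid | OC(=O)Cc1ccc(O[Si](C)(C)C(C)(C)C)cc1 | intermediate
4 | (R)-4-benzyloxazolidin-2-one | O=C1N[C@H](Cc2ccccc2)CO1 | starting material
5 | 2-[4-(tert-butyldimethylsilyloxy)phenyl]acetic pivalic anhydride | CC(C)(C)C(=O)OC(=O)Cc1ccc(O[Si](C)(C)C(C)(C)C)cc1 | intermediate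
6 | (R)-4-benzyl-3-{2-[4-(tert-butyldimethylsilyloxy)phenyl]acetyl}oxazolidin-2-one | CC(C)(C)[Si](C)(C)Oc1ccc(CC(=O)N2[C@H](Cc3ccccc3)COC2=O)cc1 | intermediate
7 | methyl 3-(3-hydroxyphenyl)propanoate | COC(=O)CCc1cccc(O)c1 | starting material
8 | 1-bromo-3-methylbut-2-ene (prenyl bromide) | CC(C)=CCBr | starting material
9 | sodium 3-(3-methoxy-3-oxopropyl)phenoxide | COC(=O)CCc1cccc([O-])c1.[Na+] | intermediate
10 | methyl 3-[3-hydroxy-4-(3-methylbut-2-en-1-yl)phenyl]propanoate | COC(=O)CCc1ccc(CC=C(C)C)c(O)c1 | intermediate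
11 | methyl 3-[3-(tert-butyldimethylsilyloxy)-4-(3-methylbut-2-en-1-yl)phenyl]propanoate | COC(=O)CCc1ccc(CC=C(C)C)c(O[Si](C)(C)C(C)(C)C)c1 | intermediate
12 | lithium (Z)-enolate of imide 6 | [Li+].[O-]/C(=C\c1ccc(O[Si](C)(C)C(C)(C)C)cc1)N1[C@H](Cc2ccccc2)COC1=O | intermediate
13 | lithium enolate of ester 11 | [Li+].[O-]C(OC)=CCc1ccc(CC=C(C)C)c(O[Si](C)(C)C(C)(C)C)c1 | intermediate
14 | methyl (2R,3R)-4-[(4R)-4-benzyl-2-oxooxazolidin-3-yl]-2-{[3-(tert-butyldimethylsilyloxy)-4-(3-methylbut-2-en-1-yl)phenyl]methyl}-3-[4-(tert-butyldimethylsilyloxy)phenyl]-4-oxobutanoate | COC(=O)[C@H](Cc1ccc(CC=C(C)C)c(O[Si](C)(C)C(C)(C)C)c1)[C@@H](C(=O)N1[C@H](Cc2ccccc2)COC1=O)c1ccc(O[Si](C)(C)C(C)(C)C)cc1 | intermediate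
15 | (2R,3R)-2-[4-(tert-butyldimethylsilyloxy)phenyl]-3-{[3-(tert-butyldimethylsilyloxy)-4-(3-methylbut-2-en-1-yl)phenyl]methyl}-4-methoxy-4-oxobutaneperoxoic acid | COC(=O)[C@H](Cc1ccc(CC=C(C)C)c(O[Si](C)(C)C(C)(C)C)c1)[C@@H](C(=O)OO)c1ccc(O[Si](C)(C)C(C)(C)C)cc1 | intermediate
16 | (2R,3R)-2-[4-(tert-butyldimethylsilyloxy)phenyl]-3-{[3-(tert-butyldimethylsilyloxy)-4-(3-methylbut-2-en-1-yl)phenyl]methyl}-4-methoxy-4-oxobutanoic acid | COC(=O)[C@H](Cc1ccc(CC=C(C)C)c(O[Si](C)(C)C(C)(C)C)c1)[C@@H](C(=O)O)c1ccc(O[Si](C)(C)C(C)(C)C)cc1 | intermediate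
17 | (2R,3R)-2-(4-hydroxyphenyl)-3-{[3-hydroxy-4-(3-methylbut-2-en-1-yl)phenyl]methyl}-4-methoxy-4-oxobutanoic acid | COC(=O)[C@H](Cc1ccc(CC=C(C)C)c(O)c1)[C@@H](C(=O)O)c1ccc(O)cc1 | target

**Totals**
Total step count: 7. Longest linear sequence: 5 steps (7 → 10 → 11 → 14 → 16 → 17; the other branch, 1 → 3 → 6 → 14 → 16 → 17, is also 5).

**Three steps most likely to fail**

Step 5 (highest risk). Homodimer of 6 competes with the cross-product. Facial control at the aryl-bearing carbon should be reliable, but the adjacent centre rests on a small transition-state preference, and lithium-bridged aggregates could instead favour the C2 epimer, so the wanted isomer may be the minor one.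
Fallback, setting out from 11 and coming back at 14: replace the oxidative coupling by an SN2 displacement in which both centres are set independently. Ester 11 is hydroxylated (KN(SiMe3)2, THF, −78 °C, then 2-(phenylsulfonyl)-3-phenyloxaziridine) to racemic methyl 2-hydroxy-3-[3-(tert-butyldimethylsilyloxy)-4-(3-methylbut-2-en-1-yl)phenyl]propanoate F3. Dess–Martin periodinane oxidises it to methyl 2-oxo-3-[3-(tert-butyldimethylsilyloxy)-4-(3-methylbut-2-en-1-yl)phenyl]propanoate F4. Asymmetric transfer hydrogenation (RuCl(p-cymene)(TsDPEN), HCO2H/Et3N, ligand enantiomer chosen to give the R alcohol) gives methyl (R)-2-hydroxy-3-[3-(tert-butyldimethylsilyloxy)-4-(3-methylbut-2-en-1-yl)phenyl]propanoate F5. Tf2O and 2,6-lutidine (CH2Cl2, −78 °C) give methyl (R)-2-(trifluoromethylsulfonyloxy)-3-[3-(tert-butyldimethylsilyloxy)-4-(3-methylbut-2-en-1-yl)phenyl]propanoate F6. The sodium enolate of 6 (NaN(SiMe3)2, THF, −78 °C) then displaces the triflate with inversion, while the auxiliary again controls the aryl-bearing carbon, giving 14.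

Step 3. Direct phenoxide C-prenylation gives a modest yield and needs separation from the O-prenyl ether, the 2-prenyl isomer and bis-prenylated material.
Fallback, setting out from 7 and coming back at 11: put a halogen at the position first and attach the prenyl group by cross-coupling. ortho-Selective bromination of 7 (NBS, catalytic iPr2NH, CH2Cl2, 0 °C) gives methyl 3-(4-bromo-3-hydroxyphenyl)propanoate F1, purified by crystallisation or chromatography. Silylation (TBSCl, imidazole, DMF) gives methyl 3-[4-bromo-3-(tert-butyldimethylsilyloxy)phenyl]propanoate F2. Linear-selective Negishi coupling with Me2C=CHCH2ZnBr (made from 8, Zn dust and LiCl in THF; Pd(OAc)2 and the biarylphosphine CPhos, THF, rt) delivers 11 directly.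

Step 6. Hydroperoxide could also hydrolyse the methyl ester, or the hindered imide could open at the ring carbonyl. Partial loss of the aryl silyl ethers is harmless because step 7 removes them anyway.
Fallback, setting out from 14 and coming back at 17: exchange the auxiliary for a fluoride-labile ester instead of hydrolysing it. Treating 14 with BrMgOCH2CH2SiMe3 (from MeMgBr and 2-(trimethylsilyl)ethanol, THF, 0 °C) gives 1-methyl 4-[2-(trimethylsilyl)ethyl] (2R,3R)-2-{[3-(tert-butyldimethylsilyloxy)-4-(3-methylbut-2-en-1-yl)phenyl]methyl}-3-[4-(tert-butyldimethylsilyloxy)phenyl]butanedioate F7. Excess Bu4NF in THF then removes the silylethyl ester and both silyl ethers in one operation to give 17.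

**Further compounds**
F1 | step 3 | methyl 3-(4-bromo-3-hydroxyphenyl)propanoate | COC(=O)CCc1ccc(Br)c(O)c1
F2 | step 3 | methyl 3-[4-bromo-3-(tert-butyldimethylsilyloxy)phenyl]propanoate | COC(=O)CCc1ccc(Br)c(O[Si](C)(C)C(C)(C)C)c1
F3 | step 5 | methyl 2-hydroxy-3-[3-(tert-butyldimethylsilyloxy)-4-(3-methylbut-2-en-1-yl)phenyl]propanoate (racemic) | COC(=O)C(O)Cc1ccc(CC=C(C)C)c(O[Si](C)(C)C(C)(C)C)c1
F4 | step 5 | methyl 2-oxo-3-[3-(tert-butyldimethylsilyloxy)-4-(3-methylbut-2-en-1-yl)phenyl]propanoate | COC(=O)C(=O)Cc1ccc(CC=C(C)C)c(O[Si](C)(C)C(C)(C)C)c1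
F5 | step 5 | methyl (R)-2-hydroxy-3-[3-(tert-butyldimethylsilyloxy)-4-(3-methylbut-2-en-1-yl)phenyl]propanoate | COC(=O)[C@H](O)Cc1ccc(CC=C(C)C)c(O[Si](C)(C)C(C)(C)C)c1
F6 | step 5 | methyl (R)-2-(trifluoromethylsulfonyloxy)-3-[3-(tert-butyldimethylsilyloxy)-4-(3-methylbut-2-en-1-yl)phenyl]propanoate | COC(=O)[C@H](OS(=O)(=O)C(F)(F)F)Cc1ccc(CC=C(C)C)c(O[Si](C)(C)C(C)(C)C)c1
F7 | step 6 | 1-methyl 4-[2-(trimethylsilyl)ethyl] (2R,3R)-2-{[3-(tert-butyldimethylsilyloxy)-4-(3-methylbut-2-en-1-yl)phenyl]methyl}-3-[4-(tert-butyldimethylsilyloxy)phenyl]butanedioate | COC(=O)[C@H](Cc1ccc(CC=C(C)C)c(O[Si](C)(C)C(C)(C)C)c1)[C@@H](C(=O)OCC[Si](C)(C)C)c1ccc(O[Si](C)(C)C(C)(C)C)cc1
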